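## Retrosynthetic overview

1. The acid is released last from its methyl ester. The enyne C(sp)–C(sp2) bond is cut by Sonogashira coupling into a ring-bearing terminal alkyne and (1E)-1-iodoundeca-1,10-diene (from dec-9-en-1-ol).
2. The route rests on the C4–C5 bond of the only ring, the 1,2-dioxane O1–O2–C3–C4–C5–C6. It is the one ring bond between two unsubstituted CH2 carbons, so it is made last, as a C4=C5 alkene, by ring-closing metathesis of an acyclic mixed peroxyketal that already holds O1–C6, O1–O2 and O2–C3.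
3. After ring closure, diimide saturates C4=C5 and acidic methanol equilibrates the ketal carbon C3 to the anomerically favoured epimer, which is the target configuration.
4. The acyclic peroxyketal comes from an iminium-catalysed asymmetric conjugate addition (sets C6) of a tertiary α-methoxy hydroperoxide to a 2,4-dienal. The hydroperoxide is built from hex-5-ynoic acid through the silylated Weinreb amide, the vinyl ketone and its dimethyl ketal.
5. Ring order: one ring only, the 3,6-dihydro-1,2-dioxine, closed in step 9.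

Key step: step 9

Remark 1: the target is read as (3R,6S), with the C3 methoxy group cis to the C6 CH2CO2H group; in the chair this is axial OMe with both carbon substituents equatorial, i.e. the thermodynamic ketal epimer.

Remark 2: the alkene on C6 of the metathesis precursor is carried as an (E)-2-phenylethenyl group instead of a bare vinyl group. The dienal then has a blocked, non-enolisable terminus (less 1,6-addition, no dienamine pathways), and the extra CHPh unit leaves as styrene, so the ring-closed product is unchanged.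

## Route

Step 1
Reactants: 1 hex-5-ynoic acid
Product: 4 6-[tri(propan-2-yl)silyl]hex-5-ynoic acid, via dilithio salt 2 (not isolated), via lithium carboxylate 3 (not isolated)
Conditions: n-BuLi (2.1 equiv), THF, −78 °C; iPr3SiCl (1.2 equiv), −78 °C to rt; 1 M HCl work-up
Reagents that add atoms: chlorotri(propan-2-yl)silane, CC(C)[Si](Cl)(C(C)C)C(C)C
Why: Double deprotonation gives the carboxylate–acetylide dianion, and C-silylation of the lithium acetylide by the hindered silyl chloride should outpace reaction at the carboxylate, which returns as the acid on acidic work-up.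

Step 2
Reactants: 4 6-[tri(propan-2-yl)silyl]hex-5-ynoic acid
Product: 6 N-methoxy-N-methyl-6-[tri(propan-2-yl)silyl]hex-5-ynamide, via acyl imidazole 5 (not isolated)
Conditions: 1,1'-carbonyldiimidazole (1.1 equiv), CH2Cl2, rt; then MeNHOMe·HCl (1.2 equiv), rt
Reagents that add atoms: N,O-dimethylhydroxylamine hydrochloride, CNOC.Cl
Why: Acyl imidazole formation followed by aminolysis is a standard Weinreb amide synthesis that leaves the silyl alkyne untouched.

Step 3
Reactants: 6 N-methoxy-N-methyl-6-[tri(propan-2-yl)silyl]hex-5-ynamide; 7 vinylmagnesium bromide (CH2=CHMgBr)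
Product: 9 8-[tri(propan-2-yl)silyl]oct-1-en-7-yn-3-one, via magnesium chelate 8 (not isolated)
Conditions: THF, −10 to 0 °C; inverse quench into cold 1 M HCl
Reagents that add atoms: none
Why: Weinreb ketone synthesis, in which the chelated tetrahedral magnesium adduct stops at mono-addition and the cold acidic inverse quench protonates the released N,O-dimethylhydroxylamine before it can add to the vinyl ketone.

Step 4
Reactants: 9 8-[tri(propan-2-yl)silyl]oct-1-en-7-yn-3-one
Product: 10 3,3-dimethoxy-8-[tri(propan-2-yl)silyl]oct-1-en-7-yne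
Conditions: MeOSiMe3 (3 equiv), TMSOTf (5 mol%), CH2Cl2, −78 °C; pyridine quench
Reagents that add atoms: methoxytrimethylsilane, CO[Si](C)(C)C
Why: Noyori ketalisation (alkoxysilane with catalytic silyl triflate at low temperature) converts enones into ketals without free methanol or protic acid, which should suppress conjugate addition to the vinyl ketone.

Step 5
Reactants: 10 3,3-dimethoxy-8-[tri(propan-2-yl)silyl]oct-1-en-7-yne
Product: 11 rac-3-hydroperoxy-3-methoxy-8-[tri(propan-2-yl)silyl]oct-1-en-7-yne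
Conditions: H2O2 (anhydrous, in Et2O, 4 equiv), camphorsulfonic acid (5 mol%), Et2O, −20 to 0 °C; NaHCO3 quench
Reagents that add atoms: hydrogen peroxide, OO
Why: Acid-catalysed perhydrolysis (transketalisation) of a dimethyl ketal, in which the 1-methoxyallyl cation should be captured by H2O2 at the ketal carbon under kinetic control at low temperature while the second exchange is slower; the new centre is racemic, which is harmless because C3 is equilibrated in step 11.

Step 6
Reactants: 11 rac-3-hydroperoxy-3-methoxy-8-[tri(propan-2-yl)silyl]oct-1-en-7-yne; 12 (2E,4E)-5-phenylpenta-2,4-dienal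
Product: 13 (3R,4E)-3-({3-methoxy-8-[tri(propan-2-yl)silyl]oct-1-en-7-yn-3-yl}peroxy)-5-phenylpent-4-enal (both ketal epimers)
Conditions: (R)-2-[diphenyl(trimethylsilyloxy)methyl]pyrrolidine (10 mol%), PhCO2H (10 mol%), toluene, 0 °C; 12 in excess (1.5 equiv)
Reagents that add atoms: none
Why: Iminium-catalysed asymmetric oxa-Michael addition (β-peroxidation of an enal with an α-alkoxy hydroperoxide), in which the diphenyl(silyloxy)methyl group of the (R)-catalyst shields one face of the s-trans (E)-iminium so that the peroxide should add to the Si face of C3 and set the 3R centre, the δ-phenyl group disfavouring 1,6-addition.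

Step 7
Reactants: 13 (3R,4E)-3-({3-methoxy-8-[tri(propan-2-yl)silyl]oct-1-en-7-yn-3-yl}peroxy)-5-phenylpent-4-enal
Product: 14 (3R,4E)-3-({3-methoxy-8-[tri(propan-2-yl)silyl]oct-1-en-7-yn-3-yl}peroxy)-5-phenylpent-4-enoic acid (both ketal epimers)
Conditions: NaClO2, NaH2PO4, 2-methylbut-2-ene (10 equiv), t-BuOH/H2O, 0 °C
Reagents that add atoms: sodium chlorite, [Na+].[O-]Cl=O
Why: Pinnick oxidation converts the aldehyde to the acid under buffered conditions that dialkyl peroxides tolerate, with 2-methylbut-2-ene scavenging hypochlorous acid away from the alkenes, and it removes the aldehyde before retro-addition can erode the C3 centre.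

Step 8
Reactants: 14 (3R,4E)-3-({3-methoxy-8-[tri(propan-2-yl)silyl]oct-1-en-7-yn-3-yl}peroxy)-5-phenylpent-4-enoic acid
Product: 15 methyl (3R,4E)-3-({3-methoxy-8-[tri(propan-2-yl)silyl]oct-1-en-7-yn-3-yl}peroxy)-5-phenylpent-4-enoate (both ketal epimers)
Conditions: Me3SiCHN2 (1.2 equiv), toluene/MeOH, 0 °C
Reagents that add atoms: (trimethylsilyl)diazomethane, C[Si](C)(C)C=[N+]=[N-]
Why: Esterification with (trimethylsilyl)diazomethane is fast and essentially neutral, avoiding the acid that would ionise the allylic peroxyketal and the base that would eliminate the β-peroxide.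

Step 9
Reactants: 15 methyl (3R,4E)-3-({3-methoxy-8-[tri(propan-2-yl)silyl]oct-1-en-7-yn-3-yl}peroxy)-5-phenylpent-4-enoate
Product: 16 methyl 2-[(6R)-3-methoxy-3-{5-[tri(propan-2-yl)silyl]pent-4-yn-1-yl}-3,6-dihydro-1,2-dioxin-6-yl]acetate (3R and 3S epimers)
Conditions: second-generation Grubbs catalyst RuCl2(=CHPh)(PCy3)(H2IMes) (10 mol%), CH2Cl2 (0.005 M), 40 °C, Ar
Reagents that add atoms: none
Why: Proposed new method: the ruthenium alkylidene is transferred onto one of the two alkenes (the vinyl group on C3 or the styryl group on C6), adds across the other in a [2+2] cycloaddition, and cycloreversion of the ruthenacyclobutane forms the C4=C5 bond with overall loss of styrene. The closest known reaction types are ring-closing metathesis of diallyl ethers and mixed allylic acetals to 3,6-dihydro-2H-pyrans, and olefin cross-metathesis on alkenes that carry dialkyl peroxides, which shows that an O–O bond can survive ruthenium carbenes. The ring closed is the six-membered 3,6-dihydro-1,2-dioxine (O1, O2, C3, C4, C5, C6), formed by ring-closing metathesis at C4=C5, and the ring forces the new alkene to be cis. No stereocentre is made: C6 is carried from step 6 and both C3 epimers should cyclise, to converge in step 11. The step needs ring closure in preference to oligomerisation, enyne metathesis and ruthenium-induced O–O cleavage; high dilution, the fully substituted C3 (gem-disubstituent effect) and the gauche C–O–O–C geometry favour closure, the tri(propan-2-yl)silyl group shields the alkyne, and the peroxide is fully alkylated with no O–H.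

Step 10
Reactants: 16 methyl 2-[(6R)-3-methoxy-3-{5-[tri(propan-2-yl)silyl]pent-4-yn-1-yl}-3,6-dihydro-1,2-dioxin-6-yl]acetate
Product: 17 methyl 2-[(6S)-3-methoxy-3-{5-[tri(propan-2-yl)silyl]pent-4-yn-1-yl}-1,2-dioxan-6-yl]acetate (3R and 3S epimers)
Conditions: KO2CN=NCO2K (excess), AcOH (slow addition), CH2Cl2, 0 °C to rt
Reagents that add atoms: none
Why: Diimide reduction transfers hydrogen concertedly to the unhindered cis ring alkene without cleaving the O–O bond, the bulky silyl group slowing reduction of the alkyne; C6 keeps its spatial arrangement and only its descriptor changes from R to S.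

Step 11
Reactants: 17 methyl 2-[(6S)-3-methoxy-3-{5-[tri(propan-2-yl)silyl]pent-4-yn-1-yl}-1,2-dioxan-6-yl]acetate
Product: 18 methyl 2-[(3R,6S)-3-methoxy-3-{5-[tri(propan-2-yl)silyl]pent-4-yn-1-yl}-1,2-dioxan-6-yl]acetate
Conditions: camphorsulfonic acid (10 mol%), MeOH (10 equiv), CH2Cl2, rt
Reagents that add atoms: methanol, CO
Why: Acid-catalysed anomerisation of the cyclic peroxyketal through the ring peroxycarbenium ion should settle on the thermodynamic epimer, with the methoxy group axial (anomeric effect) and both carbon substituents equatorial, which is 3R relative to the fixed 6S centre.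

Step 12
Reactants: 18 methyl 2-[(3R,6S)-3-methoxy-3-{5-[tri(propan-2-yl)silyl]pent-4-yn-1-yl}-1,2-dioxan-6-yl]acetate
Product: 19 methyl 2-[(3R,6S)-3-methoxy-3-(pent-4-yn-1-yl)-1,2-dioxan-6-yl]acetate
Conditions: Bu4NF (1.5 equiv), AcOH (1.5 equiv), THF, 0 °C to rt
Reagents that add atoms: none
Why: Fluoride-mediated protodesilylation of the alkynylsilane, buffered with acetic acid so that the β-peroxy ester is not exposed to a base strong enough to eliminate the peroxide.

Step 13
Reactants: 20 dec-9-en-1-ol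
Product: 21 dec-9-enal
Conditions: PhI(OAc)2 (1.1 equiv), TEMPO (10 mol%), CH2Cl2, rt
Reagents that add atoms: none
Why: Oxoammonium-mediated (TEMPO) oxidation of a primary alcohol stops at the aldehyde and leaves the terminal alkene alone.

Step 14
Reactants: 21 dec-9-enal
Product: 22 (1E)-1-iodoundeca-1,10-diene
Conditions: CrCl2 (6 equiv), CHI3 (2 equiv), THF/1,4-dioxane, 0 °C to rt, dark
Reagents that add atoms: triiodomethane, IC(I)I
Why: Takai olefination, in which the gem-dichromium species from iodoform adds to the aldehyde and eliminates to give the (E)-vinyl iodide selectively.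

Step 15
Reactants: 19 methyl 2-[(3R,6S)-3-methoxy-3-(pent-4-yn-1-yl)-1,2-dioxan-6-yl]acetate; 22 (1E)-1-iodoundeca-1,10-diene
Product: 23 methyl 2-[(3R,6S)-3-[(6E)-hexadeca-6,15-dien-4-yn-1-yl]-3-methoxy-1,2-dioxan-6-yl]acetate
Conditions: Pd(PPh3)4 (5 mol%), CuI (10 mol%), iPr2NH (3 equiv), THF, rt, degassed
Reagents that add atoms: none
Why: Sonogashira coupling of the terminal alkyne with the (E)-vinyl iodide proceeds at room temperature with retention of alkene geometry, under catalytic zerovalent palladium and a hindered amine that a saturated dialkyl peroxide should tolerate.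

Step 16
Reactants: 23 methyl 2-[(3R,6S)-3-[(6E)-hexadeca-6,15-dien-4-yn-1-yl]-3-methoxy-1,2-dioxan-6-yl]acetate
Product: 25 2-[(3R,6S)-3-[(6E)-hexadeca-6,15-dien-4-yn-1-yl]-3-methoxy-1,2-dioxan-6-yl]acetic acid, via lithium carboxylate 24 (not isolated)
Conditions: LiOH (2 equiv), THF/H2O, 0 °C; then 0.5 M HCl to pH 4, 0 °C
Reagents that add atoms: lithium hydroxide, [Li+].[OH-]
Why: Saponification with LiOH at 0 °C followed by careful acidification should free the acid without β-elimination of the peroxide or loss of the ketal.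

## Compound list

1 | hex-5-ynoic acid | C#CCCCC(=O)O | starting material
2 | lithium 6-lithiohex-5-ynoate (dilithio salt) | [Li]C#CCCCC(=O)[O-].[Li+] | intermediate
3 | lithium 6-[tri(propan-2-yl)silyl]hex-5-ynoate | CC(C)[Si](C#CCCCC(=O)[O-])(C(C)C)C(C)C.[Li+] | intermediate
4 | 6-[tri(propan-2-yl)silyl]hex-5-ynoic acid | CC(C)[Si](C#CCCCC(=O)O)(C(C)C)C(C)C | intermediate
5 | 1-(1H-imidazol-1-yl)-6-[tri(propan-2-yl)silyl]hex-5-yn-1-one (acyl imidazole) | CC(C)[Si](C#CCCCC(=O)n1ccnc1)(C(C)C)C(C)C | intermediate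
6 | N-methoxy-N-methyl-6-[tri(propan-2-yl)silyl]hex-5-ynamide | CC(C)[Si](C#CCCCC(=O)N(C)OC)(C(C)C)C(C)C | intermediate
7 | vinylmagnesium bromide | C=C[Mg]Br | starting material
8 | bromomagnesium 3-[methoxy(methyl)amino]-8-[tri(propan-2-yl)silyl]oct-1-en-7-yn-3-olate (magnesium chelate) | C=CC(O[Mg]Br)(N(C)OC)CCCC#C[Si](C(C)C)(C(C)C)C(C)C | intermediate
9 | 8-[tri(propan-2-yl)silyl]oct-1-en-7-yn-3-one | C=CC(=O)CCCC#C[Si](C(C)C)(C(C)C)C(C)C | intermediate
10 | 3,3-dimethoxy-8-[tri(propan-2-yl)silyl]oct-1-en-7-yne | C=CC(OC)(OC)CCCC#C[Si](C(C)C)(C(C)C)C(C)C | intermediate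
11 | rac-3-hydroperoxy-3-methoxy-8-[tri(propan-2-yl)silyl]oct-1-en-7-yne | C=CC(OC)(OO)CCCC#C[Si](C(C)C)(C(C)C)C(C)C | intermediate
12 | (2E,4E)-5-phenylpenta-2,4-dienal | O=C/C=C/C=C/c1ccccc1 | starting material
13 | (3R,4E)-3-({3-methoxy-8-[tri(propan-2-yl)silyl]oct-1-en-7-yn-3-yl}peroxy)-5-phenylpent-4-enal, both ketal epimers | C=CC(OC)(CCCC#C[Si](C(C)C)(C(C)C)C(C)C)OO[C@@H](/C=C/c1ccccc1)CC=O | intermediate
14 | (3R,4E)-3-({3-methoxy-8-[tri(propan-2-yl)silyl]oct-1-en-7-yn-3-yl}peroxy)-5-phenylpent-4-enoic acid, both ketal epimers | C=CC(OC)(CCCC#C[Si](C(C)C)(C(C)C)C(C)C)OO[C@@H](/C=C/c1ccccc1)CC(=O)O | intermediate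
15 | methyl (3R,4E)-3-({3-methoxy-8-[tri(propan-2-yl)silyl]oct-1-en-7-yn-3-yl}peroxy)-5-phenylpent-4-enoate, both ketal epimers (metathesis precursor) | C=CC(OC)(CCCC#C[Si](C(C)C)(C(C)C)C(C)C)OO[C@@H](/C=C/c1ccccc1)CC(=O)OC | intermediate
16 | methyl 2-[(6R)-3-methoxy-3-{5-[tri(propan-2-yl)silyl]pent-4-yn-1-yl}-3,6-dihydro-1,2-dioxin-6-yl]acetate, 3R and 3S epimers (metathesis product) | CC(C)[Si](C#CCCCC1(OC)C=C[C@@H](CC(=O)OC)OO1)(C(C)C)C(C)C | intermediate
17 | methyl 2-[(6S)-3-methoxy-3-{5-[tri(propan-2-yl)silyl]pent-4-yn-1-yl}-1,2-dioxan-6-yl]acetate, 3R and 3S epimers | CC(C)[Si](C#CCCCC1(OC)CC[C@@H](CC(=O)OC)OO1)(C(C)C)C(C)C | intermediate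
18 | methyl 2-[(3R,6S)-3-methoxy-3-{5-[tri(propan-2-yl)silyl]pent-4-yn-1-yl}-1,2-dioxan-6-yl]acetate | CC(C)[Si](C#CCCC[C@]1(OC)CC[C@@H](CC(=O)OC)OO1)(C(C)C)C(C)C | intermediate
19 | methyl 2-[(3R,6S)-3-methoxy-3-(pent-4-yn-1-yl)-1,2-dioxan-6-yl]acetate | C#CCCC[C@]1(OC)CC[C@@H](CC(=O)OC)OO1 | intermediate
20 | dec-9-en-1-ol | C=CCCCCCCCCO | starting material
21 | dec-9-enal | C=CCCCCCCCC=O | intermediate
22 | (1E)-1-iodoundeca-1,10-diene | C=CCCCCCCC/C=C/I | intermediate
23 | methyl 2-[(3R,6S)-3-[(6E)-hexadeca-6,15-dien-4-yn-1-yl]-3-methoxy-1,2-dioxan-6-yl]acetate | C=CCCCCCCC/C=C/C#CCCC[C@]1(OC)CC[C@@H](CC(=O)OC)OO1 | intermediate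
24 | lithium 2-[(3R,6S)-3-[(6E)-hexadeca-6,15-dien-4-yn-1-yl]-3-methoxy-1,2-dioxan-6-yl]acetate | C=CCCCCCCC/C=C/C#CCCC[C@]1(OC)CC[C@@H](CC(=O)[O-])OO1.[Li+] | intermediate
25 | 2-[(3R,6S)-3-[(6E)-hexadeca-6,15-dien-4-yn-1-yl]-3-methoxy-1,2-dioxan-6-yl]acetic acid | C=CCCCCCCC/C=C/C#CCCC[C@]1(OC)CC[C@@H](CC(=O)O)OO1 | target

## Step count and risks

Total step count: 16 steps. Longest linear sequence: 14 steps (steps 1–12, then 15 and 16); steps 13 and 14 make the tail.

**Step 9 (ring-closing metathesis).** The ruthenium carbene may be consumed by electron transfer to the O–O bond, or intermolecular metathesis and enyne metathesis may outpace closure onto the hindered vinyl group on C3. The fallback sets out from Weinreb amide 6 and comes back at 18, closing the ring at O2–C3 by known peroxyketal chemistry instead of at C4–C5.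
- Addition of but-3-en-1-ylmagnesium bromide to 6 (THF, 0 °C) should give 10-[tri(propan-2-yl)silyl]dec-1-en-9-yn-5-one F1.
- HC(OMe)3, MeOH and catalytic TsOH convert it into (6,6-dimethoxydec-9-en-1-yn-1-yl)tri(propan-2-yl)silane F2.
- Cross-metathesis with crotonaldehyde (second-generation Hoveyda–Grubbs catalyst RuCl2(=CH-C6H4-2-OiPr)(H2IMes), CH2Cl2, 40 °C, no peroxide yet present) gives (2E)-6,6-dimethoxy-11-[tri(propan-2-yl)silyl]undec-2-en-10-ynal F3.
- 2-Hydroperoxy-2-methoxypropane F4, made by ozonolysis of 2,3-dimethylbut-2-ene in methanol, is added to F3 with the (R)-catalyst of step 6. A simple β-alkyl enal is the best established substrate class for this peroxidation. The product is (3S)-6,6-dimethoxy-3-[(2-methoxypropan-2-yl)peroxy]-11-[tri(propan-2-yl)silyl]undec-10-ynal F5.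
- Pinnick oxidation gives (3S)-6,6-dimethoxy-3-[(2-methoxypropan-2-yl)peroxy]-11-[tri(propan-2-yl)silyl]undec-10-ynoic acid F6, and (trimethylsilyl)diazomethane gives methyl (3S)-6,6-dimethoxy-3-[(2-methoxypropan-2-yl)peroxy]-11-[tri(propan-2-yl)silyl]undec-10-ynoate F7.
- Camphorsulfonic acid in MeOH/CH2Cl2 removes the 2-methoxypropan-2-yl group, and the freed C6 hydroperoxide closes onto the C3 ketal carbon under the thermodynamic control of step 11, giving 18 directly.

**Step 6 (asymmetric peroxidation).** Addition of the hindered tertiary hydroperoxide to the dienal may be slow and reversible, so that the peroxy enamine collapses with O–O cleavage to the epoxy aldehyde, or pairing of the racemic hydroperoxide with the chiral catalyst lowers facial selectivity. The fallback sets out from dienal 12 (and uses ketal 10) and comes back at 15. It sets C6 with a small hydroperoxide and forms the O2–C3 bond afterwards by peroxyketal exchange, so hydroperoxide 11 is not needed.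
- Dienal 12 is peroxidised with 2-hydroperoxy-2-methoxypropane F4 and the same (R)-catalyst to give (3R,4E)-3-[(2-methoxypropan-2-yl)peroxy]-5-phenylpent-4-enal F8.
- Pinnick oxidation gives (3R,4E)-3-[(2-methoxypropan-2-yl)peroxy]-5-phenylpent-4-enoic acid F9, and (trimethylsilyl)diazomethane gives methyl (3R,4E)-3-[(2-methoxypropan-2-yl)peroxy]-5-phenylpent-4-enoate F10.
- Pyridinium p-toluenesulfonate in methanol releases methyl (3R,4E)-3-hydroperoxy-5-phenylpent-4-enoate F11.
- Acid-catalysed exchange of F11 with ketal 10 (camphorsulfonic acid cat., CH2Cl2, 4 Å molecular sieves, 0 °C) gives 15.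

**Step 4 (ketalisation of the vinyl ketone).** Conjugate addition of the methoxy nucleophile to the activated vinyl ketone, or its polymerisation, may compete with ketal formation. The fallback sets out from enone 9 and comes back at 10, masking the vinyl group during ketalisation.
- Benzeneselenol (from PhSeSePh and NaBH4 in EtOH, then AcOH) adds to 9 to give 1-(phenylselanyl)-8-[tri(propan-2-yl)silyl]oct-7-yn-3-one F12.
- HC(OMe)3, MeOH and catalytic TsOH give 3,3-dimethoxy-1-(phenylselanyl)-8-[tri(propan-2-yl)silyl]oct-7-yne F13.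
- NaIO4 with NaHCO3 in aqueous MeOH gives 1-(benzeneseleninyl)-3,3-dimethoxy-8-[tri(propan-2-yl)silyl]oct-7-yne F14, which undergoes selenoxide syn-elimination at rt to give 10.

## Further compounds

F1 | step 9 | 10-[tri(propan-2-yl)silyl]dec-1-en-9-yn-5-one | C=CCCC(=O)CCCC#C[Si](C(C)C)(C(C)C)C(C)C
F2 | step 9 | (6,6-dimethoxydec-9-en-1-yn-1-yl)tri(propan-2-yl)silane | C=CCCC(OC)(OC)CCCC#C[Si](C(C)C)(C(C)C)C(C)C
F3 | step 9 | (2E)-6,6-dimethoxy-11-[tri(propan-2-yl)silyl]undec-2-en-10-ynal | O=C/C=C/CCC(OC)(OC)CCCC#C[Si](C(C)C)(C(C)C)C(C)C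
F4 | step 9 | 2-hydroperoxy-2-methoxypropane | COC(C)(C)OO
F5 | step 9 | (3S)-6,6-dimethoxy-3-[(2-methoxypropan-2-yl)peroxy]-11-[tri(propan-2-yl)silyl]undec-10-ynal | O=CC[C@H](CCC(OC)(OC)CCCC#C[Si](C(C)C)(C(C)C)C(C)C)OOC(C)(C)OC
F6 | step 9 | (3S)-6,6-dimethoxy-3-[(2-methoxypropan-2-yl)peroxy]-11-[tri(propan-2-yl)silyl]undec-10-ynoic acid | OC(=O)C[C@H](CCC(OC)(OC)CCCC#C[Si](C(C)C)(C(C)C)C(C)C)OOC(C)(C)OC
F7 | step 9 | methyl (3S)-6,6-dimethoxy-3-[(2-methoxypropan-2-yl)peroxy]-11-[tri(propan-2-yl)silyl]undec-10-ynoate | COC(=O)C[C@H](CCC(OC)(OC)CCCC#C[Si](C(C)C)(C(C)C)C(C)C)OOC(C)(C)OC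
F8 | step 6 | (3R,4E)-3-[(2-methoxypropan-2-yl)peroxy]-5-phenylpent-4-enal | O=CC[C@H](/C=C/c1ccccc1)OOC(C)(C)OC
F9 | step 6 | (3R,4E)-3-[(2-methoxypropan-2-yl)peroxy]-5-phenylpent-4-enoic acid | OC(=O)C[C@H](/C=C/c1ccccc1)OOC(C)(C)OC
F10 | step 6 | methyl (3R,4E)-3-[(2-methoxypropan-2-yl)peroxy]-5-phenylpent-4-enoate | COC(=O)C[C@H](/C=C/c1ccccc1)OOC(C)(C)OC
F11 | step 6 | methyl (3R,4E)-3-hydroperoxy-5-phenylpent-4-enoate | COC(=O)C[C@H](/C=C/c1ccccc1)OO
F12 | step 4 | 1-(phenylselanyl)-8-[tri(propan-2-yl)silyl]oct-7-yn-3-one | O=C(CC[Se]c1ccccc1)CCCC#C[Si](C(C)C)(C(C)C)C(C)C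
F13 | step 4 | 3,3-dimethoxy-1-(phenylselanyl)-8-[tri(propan-2-yl)silyl]oct-7-yne | COC(CC[Se]c1ccccc1)(OC)CCCC#C[Si](C(C)C)(C(C)C)C(C)C
F14 | step 4 | 1-(benzeneseleninyl)-3,3-dimethoxy-8-[tri(propan-2-yl)silyl]oct-7-yne | COC(CC[Se](=O)c1ccccc1)(OC)CCCC#C[Si](C(C)C)(C(C)C)C(C)C
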